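All runs come from a simulation with constants of no real substance, noise included.

In a one-step world, with target passing first order into isomer of the product, the ratio of isomer to target begins at nothing and grows with time. The birch run tests that picture.

- birch: starting material 0.050 M; protic impurity 1 mM; capture agent 3.8 mM; run made earlier
- flask: starting material 0.050 M; protic impurity 1.00 mM; capture agent 2.50 mM; time 15 min

- birch (time / s: isomer of the product / %, target / %): 25.0: 0.8, 18.2; 50.0: 1.7, 29.5; 60.0: 2.3, 31.5; 90.0: 3.0, 32.9

(readings scatter by 0.3 percentage points)

- no earlier run changes the charge of capture agent; that part of a forecast is a guess

* ratio of isomer of the product to target at 4.0 s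
* ratio of isomer of the product to target at 50 s
* ratio of isomer of the product to target at 15 min

The middle of the birch run gives a reading of the constant. In that run, between 50.0 s and 90.0 s, target stands near 31.5% while isomer gains 1.3 percentage points. Dividing that gain by the time and by the target gives a first-order constant of 0.00103 s⁻¹. From it comes the leak half-life, 11.2 min, the time in which such a passage halves a standing amount of target. The reading carries a scatter of about a third of the gain.

The earliest birch reading tests the picture. While target climbs from nothing, a leak gives a ratio of half the constant times the time, so 0.0129 at 25.0 s, but the birch readings there give 0.0440. Going round again, the remainder, 0.0311, is taken as an opening ratio, a selectivity factor, with isomer appearing beside target from the start. Put back and carried over to the new flask, this gives 0.0331 at 4.0 s and 0.0569 at 50 s.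

At the end of the new flask, 15 min is longer than the leak half-life, so the opening ratio is dropped and isomer is counted as what target has lost: the exponential of constant times time, less one, gives 1.53. This reckoning holds no term for capture agent, and that is a guess, since no earlier run changes its charge.

The forecast gives 0.045, 0.08 and 1.1, the last lower than this reckoning and one that, in its words, “rests on the capture guess”. The flask gives 0.0319, 0.0629 and 1.39.

    starting material → open intermediate (k = 0.0310 s⁻¹)
    open intermediate ⇌ target (K = 2.00, k = 0.0760 s⁻¹)
    open intermediate ⇌ isomer of the product (K = 40.0, k = 0.00230 s⁻¹)
    starting material + protic impurity → quenched substrate (k = 13.0 M⁻¹ s⁻¹)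
    starting material + open intermediate → side product (k = 1.00 M⁻¹ s⁻¹)
    open intermediate + capture agent → trapped intermediate (k = 1.60 M⁻¹ s⁻¹)

In this flask isomer draws level with target at 11.6 min, while the reckoning puts that moment at the leak half-life, 11.2 min, and the final ratio stands below the reckoned one. The neighbouring flask is charged with 4.30 mM of capture agent instead of 2.50 mM. The same reckoning, having no capture term, gives 1.53 there again. That neighbouring flask ends with 8.60% trapped intermediate against 5.00% in this flask, with 25.2% isomer and 18.0% target, at a ratio of 1.40.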